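Atom labels used throughout (target numbering): ring C = C1 (tertiary carbinol), C2 (ketone), C3 (CHOH), C4 (hemiketal carbon), C5 (CH), C6 (CHMe), C7 (sp2, shared with ring D); ring D = C1, C7, C8 (=CH), C9 (C=O), C10 (CMe2); C11 = CH2 between C5 and the pyrone; pyrone atoms O1', C2'–C6'. Ring A = pyrone, ring B = dihydropyran (O, C4, C5, C11, C3', C4'). With these labels the target is (1R,3R,4S,5R,6R). The same labels are kept for the diquinanes, which simply lack C3 and C4 and have a C2–C5 bond.

Remark on the chemistry: the key-step compounds 12 and 16 carry C1 and C6 in the target configuration and a cis ring fusion, so no correction of constitution is needed. What has to be improved is the way C6 is reached: in the cis-fused diquinane the C6 methyl must sit on the concave face (trans to the C1 oxygen), which a conjugate addition/ring closure sequence is not expected to deliver directly.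

Assumption: C3, C4 and C5 of the target belong to a ring–chain tautomeric 2-hydroxy-1,3-diketone/hemiketal system, and the target is taken to be its most stable stereoisomer (trans-fused rings B and C, axial anomeric hydroxyl).

Structural features

The target is a tetracycle: a fully substituted 4-oxy-5,6-dimethyl-2-pyrone (ring A) is fused through C3'–C4' to a dihydropyran (ring B), which shares the C4–C5 bond with a seven-membered carbocycle (ring C), itself fused at C1–C7 to a 4-hydroxy-5,5-dimethylcyclopent-2-enone (ring D). Ring C carries four contiguous stereocentres, C3 (secondary alcohol), C4 (hemiketal), C5 and C6 (methyl), plus the isolated tertiary carbinol C1, which is separated from C6 by the sp2 carbon C7 and from C3 by the C2 ketone; the C1 oxygen and the C6 methyl lie on opposite faces of ring C. The hemiketal is a masked 2-hydroxy-1,3-diketone, so C3, C4 and C5 can epimerise through the open form. The C1 carbinol is at once an α-ketol (acyloin shift) and the β-hydroxyl of the C9 ketone (retro-aldol through C1–C10), the enone has a γ-hydrogen at C6, and the pyrone methyl groups are acidic toward strong base. The real difficulty is the seven-membered ring with oxygen on C2, C3 and C4 next to a quaternary carbinol, together with the C1/C6 relationship, which has to be relayed through a ring-fusion carbon (C7) that ends up sp2. The key step exploits the 1,3-dicarbonyl arc C2–C3–C4: taking C3 and C4 out and joining C2 to C5 leaves a cyclopentanone (C1, C2, C5, C6, C7) fused to ring D at C1–C7, so ring C is a cis-bicyclo[3.3.0]octanone enlarged by two carbons. Because C1 is quaternary, that cyclopentanone can enolise only toward C5, the carbon that must end up bonded to the new C4 carbonyl.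

Logic of the disconnections

26 to 24: the C3–OH and C4–OH bonds are removed together, leaving a C3=C4 enol ether. Both oxygens can then come from one oxidative hydration of an electron-rich double bond, and the three labile centres (C3, C4, C5) are set last, where they can equilibrate. Two stereocentres and the most fragile array disappear. The forward step needs an oxidant that chooses the enol ether over the enone and the pyrone, and it relies on the target being the thermodynamic isomer.

24 to 23: the C7=C8 double bond is removed. In 23 the C9 ketone is the only carbonyl that can enolise normally, so the dehydrogenation has no regiochemical competitor. The gain is a saturated, cis-fused ring system in which C7 is a stereocentre that can relay configuration. The forward step must work without base.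

23 to 21: water is added back across C3=C4 and C9 is re-masked as its dioxolane. 21 is the direct product of ring B formation, and the ketal is what protected C9 during the carbanion chemistry. The forward step needs acid strong enough for a hindered dioxolane yet mild enough to spare the α-ketol.

21 to 17 and 18: the C11–C3' bond and the ring B O–C4 bond are cut. Ring A is thereby bought, and ring B is seen as the result of a conjugate addition followed by ring–chain tautomerism. The forward step requires the pyrone carbon nucleophile to outrun the diketone of 17, and C5 to settle trans to the C6 methyl.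

17 to 16: the C5–C11 bond is cut. C5 is the only γ-methylene of the diketone, because C1 is quaternary. The simplification is loss of one carbon and one stereocentre; the demand is a polyanion that reacts at carbon C5 and not at C3 or oxygen.

16 to 12 and 13 (key): the C2–C3 and C4–C5 bonds are cut and C2 is rejoined to C5, so that C3 and C4 leave as a two-carbon unit delivered by 13. The seven-membered ring, hard to close directly, becomes an easily made cis-diquinane. The forward step must add the two carbons with the right orientation and then break the C2–C5 bond and not the C2–C3 bond.

12 to 11 to 10: the silyl groups are removed and then the C6–H bond, giving a C5=C6 double bond. This lets C6 be set from C1 by hydrogen delivery to the hydroxyl face, so that C6 need not be correct earlier. The demand is clean facial selectivity in the hydrogenation.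

10 to 7 to 6: the C5=C6 double bond is traced back to the saturated ketol with the opposite (convex) C6 configuration, through its enol ether. This accepts the diastereomer that conjugate addition and ring closure are expected to give. The forward step is a dehydrogenation that must remove a hydrogen on the concave face.

6 to 5: the C1–C2 bond is cut (aldehyde carbon C2 as acyl anion, ketone C1 as acceptor). This opens the ketol to a keto-aldehyde whose only ring is ring D; the cis ring fusion makes C1 depend on C7. The forward step needs umpolung of an enolisable aldehyde.

5 to 3 and 4: the C6–C7 bond is cut. This is a conjugate addition of the ring D enol ether to a four-carbon enal and the source of absolute configuration. The forward step must control the face of the enal β-carbon.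

3 to 2 to 1: the enol silyl group and then the dioxolane are removed. The symmetrical dione is desymmetrised only by protection, and the single enolisable position of 2 fixes where C7 is.

Other disconnections considered

Alternative 1: The cut removes ring A last, through the pyrone C4'–C5' and O1'–C6' bonds, leaving 2-butyne A3 and a ring B/C/D carboxylic acid A2 (a dihydropyran with a vinylic C4'–H and the carboxyl group on C3'; C4 as methyl ketal; C1 and C3 hydroxyls as triethylsilyl ethers). In the forward key step [Cp*RhCl2]2 with Ag2CO3 would metalate the vinylic C–H cis to the carboxylate, insert A3 and form the C–O bond by reductive elimination to give A1; ketal and silyl ethers would then be removed.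
- In favour: a symmetrical alkyne poses no regiochemical question, and ring A comes from a C4 feedstock. The hemiketal and the C3 hydroxyl are already in place and protected, so nothing has to be oxidised next to the pyrone. On this point the alternative is better than the chosen plan, which runs two oxidations (steps 13 and 14) with the pyrone present.
- Against, here: it removes the easiest ring. A2 still holds the whole seven-membered ketol array and the cyclopentenone, so ring C must be made anyway, and ring B must then be built as a β-alkoxyacrylic acid, which costs more than the conjugate addition of 18. A2 is a vinylogous carbonic acid derivative that may decarboxylate at the temperature such annulations need, and the enone could compete for the metal.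
- Comparison: in structure both plans fix C5 before ring B is complete and neither creates a stereocentre in its key step (equal). In mechanism the alternative is an organometallic C–H functionalisation, against a polar cycloaddition/fragmentation whose orientation is fixed by enol ether polarity. In step economy the chosen plan buys ring A and needs no protecting group after step 12, whereas A1 still carries three.

Alternative 2: The cut is the C1–C10 bond of ring D, and behind it the enedione is folded back into a 2-isopropylfuran fused to ring C, A5 (furan carbons = C1, C7, C8, C9). In the forward key step a peracid (m-CPBA) would open A5 to the Z-enedione A6, and K2CO3 in methanol would let the isopropyl ketone enolate (C10) add to the ring C ketone (C1) to give A4.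
- In favour: the enone, the tertiary carbinol and the gem-dimethyl group arrive together at the right oxidation level, so no dehydrogenation of ring D is needed (better than step 13). Because the aldol is reversible, C1 can settle relative to C6. A furan is a robust masked 1,4-dicarbonyl.
- Against, here: ring C must already exist, so the seven-membered ring problem is moved, not solved. C2 (ketal) and C4 (silyl ether) still need adjusting and C3 and C5 still need functionalising, so the endgame is no shorter. The aldol joins two fully substituted carbons beside a ketal, and the sense and size of the thermodynamic preference at C1 is an assumption. A6 may isomerise or take up methoxide.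
- Comparison: in structure the chosen plan fixes C1 kinetically through the cis ring fusion of step 4, which is firmer than an equilibrium; it pays for this with the C6 correction (steps 5–7), which the alternative does not need (better there). In mechanism the alternative is oxidative ring opening plus reversible aldol, against cycloaddition/retro-aldol. Step economy is comparable once the origin of A5 is counted.

Alternative 3: The cut is the C4–C5 bond. In the forward key step Bu3SnH with AIBN would turn the phenyl selenoester A8 (an E-β-methoxyacryloyl unit on C1 of a cyclopentenone that carries an isopropenyl group on C7) into an acyl radical at C4; this would add to the terminal carbon of the isopropenyl group (7-endo), and hydrogen transfer to the delocalised C6 radical would give A7.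
- In favour: ring C is closed directly on a finished ring D, so no late dehydrogenation is needed (better than the chosen plan). C2 and C4 emerge differentiated as enol ether and ketone, so C5 can be functionalised by ordinary α'-enolate chemistry. This is better than the chosen plan, whose diketone 16 needs a polyanion to tell C5 from C3.
- Against, here: C6 is set by hydrogen-atom transfer to a planar radical, with only the remote C1 silyloxy group to bias the face. 6-exo closure, simple reduction of the acyl radical and loss of acryloyl geometry compete. A quaternary C1 bearing three different unsaturated groups needs its own asymmetric construction, and tin and selenium reagents are stoichiometric.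
- Comparison: in structure the chosen plan sets C6 by hydroxyl-directed hydrogenation, which is more dependable. In mechanism a radical chain with a kinetically chosen ring size stands against a polar process whose regiochemistry is not in doubt. In step economy the alternative is probably shorter after its key step and longer before it.

Key step: step 9

Step 1
Reactants: 1 2,2-dimethylcyclopentane-1,3-dione
Product: 2 6,6-dimethyl-1,4-dioxaspiro[4.4]nonan-7-one (mono-ethylene ketal; ketal carbon = future C9; free ketone = future C1)
Conditions: ethylene glycol (1.05 equiv), p-TsOH·H2O (2 mol%), benzene, reflux, azeotropic removal of water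
Reagents that add atoms: ethylene glycol OCCO
Why: Acid-catalysed ketalisation; the two carbonyls are equivalent, so mono-protection needs only control of stoichiometry, and the remaining carbonyl, now flanked by a quaternary carbon and a dioxolane, reacts more slowly.

Step 2
Reactants: 2 6,6-dimethyl-1,4-dioxaspiro[4.4]nonan-7-one
Product: 3 [(6,6-dimethyl-1,4-dioxaspiro[4.4]non-7-en-7-yl)oxy]trimethylsilane
Conditions: LiN(iPr)2 (1.1 equiv), THF, −78 °C; Me3SiCl (1.3 equiv), −78 → 0 °C
Reagents that add atoms: chlorotrimethylsilane C[Si](C)(C)Cl
Why: Enolate O-silylation; the ketone has hydrogen on one α-carbon only (the other is CMe2), so a single enol ether (C1=C7 in target numbering) can form.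

Step 3
Reactants: 3 [(6,6-dimethyl-1,4-dioxaspiro[4.4]non-7-en-7-yl)oxy]trimethylsilane; 4 (E)-but-2-enal (crotonaldehyde)
Product: 5 (3S)-3-[(8R)-6,6-dimethyl-7-oxo-1,4-dioxaspiro[4.4]nonan-8-yl]butanal (6S,7R in target numbering)
Conditions: (2R,5R)-5-benzyl-2-tert-butyl-3-methylimidazolidin-4-one·CF3CO2H (20 mol%), 4 (3 equiv), H2O (2 equiv), CH2Cl2, −40 °C
Reagents that add atoms: none
Why: Organocatalytic Mukaiyama–Michael addition: the enol silane attacks the β-carbon of the E-iminium ion on the face left open by the benzyl group, which for this catalyst enantiomer should give 6S by analogy with other π-nucleophiles (the mirror-image catalyst would be used if the sense proved opposite). An open transition state between an E-enol silane and an E-iminium ion is expected to favour the syn adduct (7R), but this centre is not relied on because it is equilibrated in step 4.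

Step 4
Reactants: 5 (3S)-3-[(8R)-6,6-dimethyl-7-oxo-1,4-dioxaspiro[4.4]nonan-8-yl]butanal
Product: 6 exo-methyl diquinane ketol (1R,6S,7R): cis-bicyclo[3.3.0]octane with C2 ketone; C1 tertiary OH; C6 methyl cis to H-7 and to the C1 oxygen; C9 dioxolane; C10 gem-dimethyl
Conditions: 2-(pentafluorophenyl)-6,7-dihydro-5H-pyrrolo[2,1-c][1,2,4]triazol-2-ium tetrafluoroborate (10 mol%), DBU (0.3 equiv), toluene (0.02 M), 40 °C
Reagents that add atoms: none
Why: Carbene-catalysed intramolecular crossed benzoin reaction: the acyl anion equivalent formed at the aldehyde carbon (C2) adds to the ring D ketone (C1) and closes the five-membered ketol; only the cis-fused bicycle is accessible, so C1 follows C7 (1R from 7R). DBU should interconvert the C7 epimers of 5 faster than they cyclise, and closure with the C6 methyl on the convex face should be preferred, so both epimers converge on 6; C6 is β to both carbonyls and cannot epimerise.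

Step 5
Reactants: 6 exo-methyl diquinane ketol
Product: 7 bis(trimethylsilyl) derivative of 6 (C2=C5 trimethylsilyl enol ether; C1 trimethylsilyl ether)
Conditions: Me3SiOTf (2.5 equiv), Et3N (4 equiv), CH2Cl2, 0 °C
Reagents that add atoms: trimethylsilyl trifluoromethanesulfonate C[Si](C)(C)OS(=O)(=O)C(F)(F)F
Why: Soft enolisation and silylation; C1 is quaternary, so the enol ether can only be C2=C5, and the tertiary hydroxyl is silylated in the same operation.

Step 6
Reactants: 7 bis(trimethylsilyl) derivative of 6
Product: 10 diquinane enone ketol (1R,7R; C5=C6 double bond; C2 ketone; free C1 hydroxyl), via exo-bromoketone 8 (not isolated), via silyl ether enone 9 (not isolated)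
Conditions: NBS (1.05 equiv), THF, −78 → 0 °C; solvent exchange; Li2CO3 (3 equiv), LiBr (3 equiv), DMF, 110 °C; then 10% aq. citric acid, MeOH, 20 °C
Reagents that add atoms: none
Why: α-Bromination of the silyl enol ether from the convex face followed by E2 dehydrobromination: the convex bromide is anti-periplanar to the concave C6–H, the only β-hydrogen, so an anti elimination is matched to this epimer where a syn elimination would not be. The C6 stereocentre is erased on purpose, and the mild acid wash removes the tertiary silyl ether.

Step 7
Reactants: 10 diquinane enone ketol
Product: 11 endo-methyl diquinane ketol (1R,6R,7R): as 6 but with the C6 methyl trans to H-7 and to the C1 oxygen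
Conditions: H2 (1 atm), [Ir(cod)(PCy3)(py)]PF6 (5 mol%), CH2Cl2, 20 °C
Reagents that add atoms: none
Why: Hydroxyl-directed homogeneous hydrogenation: iridium bound to the C1 hydroxyl, which lies on the convex face, delivers hydrogen to that face of C5=C6, which is also the sterically open one. The new C6–H is therefore cis to the C1 oxygen and the methyl is placed on the concave face (6R), the relationship the target requires.

Step 8
Reactants: 11 endo-methyl diquinane ketol
Product: 12 bis(trimethylsilyl) diquinane enol ether (1R,6R,7R; C2(OSiMe3)=C5; C1–OSiMe3)
Conditions: Me3SiOTf (2.5 equiv), Et3N (4 equiv), CH2Cl2, 0 °C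
Reagents that add atoms: trimethylsilyl trifluoromethanesulfonate C[Si](C)(C)OS(=O)(=O)C(F)(F)F
Why: Soft enolisation and silylation as in step 5; the enol ether again has only one possible position, and the stereocentres C1, C6 and C7 are not involved.

Step 9
Reactants: 12 bis(trimethylsilyl) diquinane enol ether; 13 trichloroacetyl chloride
Product: 16 hydroazulene 1,3-diketone ketol (1R,6R,7R; cis-bicyclo[5.3.0]decane; C2 and C4 ketones; C1 hydroxyl; C9 dioxolane), via dichlorocyclobutanone 14 (not isolated), via siloxycyclobutanone 15 (not isolated)
Conditions: 13 (2 equiv), Zn–Cu couple (4 equiv), Et2O–DME (9:1), 0 → 20 °C; then AcOH (8 equiv), MeOH, 0 → 20 °C (zinc still present); filtration; Et3N·3HF (3 equiv), THF, 20 °C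
Reagents that add atoms: dichloroketene ClC(Cl)=C=O (made in the flask from 13)
Why: Zinc reduces 13 to dichloroketene, whose electrophilic carbonyl carbon (the future C4) is attacked by the nucleophilic C5 of the enol ether, and the CCl2 carbon (the future C3) then bonds to the siloxy carbon C2, in one asynchronous [2+2] event or through a short-lived oxocarbenium–enolate pair, to give 14. The closest known reaction type is the cycloaddition of dichloroketene to trimethylsilyl enol ethers of cycloalkanones followed by dechlorination and ring opening to cycloalkane-1,3-diones. Zinc in acetic acid removes both chlorines through zinc enolates (15), and fluoride-assisted loss of the C2 silyl group turns the β-siloxy ketone into a push–pull system in which the C2–C5 bond, common to the four- and five-membered rings, breaks in a retro-aldol sense, after which the C4 enol tautomerises so that C5 becomes CH2. The only ring closed is the cyclobutanone, by a polarised two-bond cycloaddition (C5–C4 first, then four-membered closure of C3 onto C2); ring C is not closed by cyclisation but appears when the fusion bond of the bicyclo[3.2.0]heptanone is cut. No stereocentre is created: the two centres formed in 14 (C2 and C5) are erased in the fragmentation, so the face on which the ketene approaches is immaterial, and C1, C6 and C7 are untouched. The step needs the right orientation of the cycloaddition, which the polarity of the enol ether secures (and the enol ether itself can only be C2=C5 because C1 is quaternary). It also needs cleavage of C2–C5 and not C2–C3, which should be favoured because it relieves the strain of the fused bicycle and gives the more substituted enol. The dioxolane should survive because buffered fluoride, not hot aqueous acid, triggers the last stage, and the tertiary C1 silyl ether is cleaved in the same operation.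

Step 10
Reactants: 16 hydroazulene 1,3-diketone ketol
Product: 17 C5-(dimethylaminomethyl) derivative of 16 (Mannich base; mixture of C5 epimers)
Conditions: LiN(iPr)2 (3.3 equiv), THF–DMPU, −78 → −20 °C; CH2=NMe2+ I− (1.3 equiv), −78 → 0 °C; aq. NH4Cl
Reagents that add atoms: dimethyl(methylene)ammonium iodide C=[N+](C)C.[I-]
Why: γ-Functionalisation of a β-diketone polyanion (Mannich-type aminomethylation): once the hydroxyl and C3 are deprotonated, the third equivalent of base can only remove a C5 hydrogen because C1 is quaternary, and this last-formed, most basic carbanion is the one that attacks the iminium salt. The C5 configuration is immaterial, since C5 becomes sp2 in step 11.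

Step 11
Reactants: 17 C5-(dimethylaminomethyl) derivative of 16; 18 4-hydroxy-5,6-dimethyl-2H-pyran-2-one
Product: 21 tetracyclic hemiketal (ring B closed between the pyrone oxygen and C4; C3 methylene; C9 dioxolane; C1 C4 C5 C6 configured as in the target), via exo-methylene enone 19 (not isolated), via ring-opened adduct 20 (not isolated)
Conditions: 18 (2 equiv), 1,4-dioxane, 90 °C
Reagents that add atoms: none
Why: Thermal β-elimination of dimethylamine from the Mannich base gives the C5 exocyclic enone, to which C3' of the pyrone (present as the pyronate, a stronger acid than the diketone) adds in a Michael reaction; the 4'-hydroxyl then closes the six-membered hemiketal on the neighbouring C4 ketone, the ring–chain tautomerism typical of 3-(3-oxoalkyl)-4-hydroxypyranones. C5 is α to the C4 carbonyl in the open form and should settle trans to the C6 methyl, and C4 should take the axial, anomerically stabilised hydroxyl.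

Step 12
Reactants: 21 tetracyclic hemiketal
Product: 23 cyclic vinylogous ester (C3=C4 double bond with C4 bonded to the pyrone oxygen; C2 and C9 ketones; C1 hydroxyl), via hemiketal triketone 22 (not isolated)
Conditions: 2 M HCl, THF, 40 °C; then PPTS (0.2 equiv), benzene, 4 Å molecular sieves, 50 °C
Reagents that add atoms: water O
Why: Acetal hydrolysis frees the C9 ketone; the hemiketal is a β-hydroxy ketone with respect to C2, and acid-catalysed loss of water (C4–OH with C3–H) gives the conjugated cyclic vinylogous ester. This locks ring B, takes the acidic C3 methylene out of play and leaves the C9 ketone as the only carbonyl that can enolise in the normal sense.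

Step 13
Reactants: 23 cyclic vinylogous ester
Product: 24 ring D enone (as 23 with a C7=C8 double bond)
Conditions: IBX (2 equiv), 4-methoxypyridine N-oxide (2 equiv), DMSO, 25 °C
Reagents that add atoms: none
Why: IBX dehydrogenation of a ketone to an enone: only the C9 ketone has an α-methylene (C8) with a β-hydrogen (C7–H), C2 is a vinylogous ester carbonyl, the tertiary hydroxyl cannot be oxidised, and no base is present that could touch the pyrone methyl groups or start a retro-aldol cleavage. C7 becomes sp2 here, which is why its configuration was needed only as a relay.

Step 14
Reactants: 24 ring D enone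
Product: 26 CNP0525404.1 (1R,3R,4S,5R,6R), via acetal epoxide 25 (not isolated)
Conditions: dimethyldioxirane (1.2 equiv), acetone, −40 → 0 °C; then THF–H2O (4:1), PPTS (0.1 equiv), 20 °C
Reagents that add atoms: dimethyldioxirane CC1(C)OO1; water O
Why: Epoxidation of the enol ether double bond C3=C4, the only electron-rich alkene (enone and pyrone are electron-poor), in the manner of a glycal oxidation; water then opens the acetal epoxide at C4 through the oxocarbenium ion and gives the C3 and C4 hydroxyls trans to each other. The face of attack is not relied on: C3, C4 and C5 can all equilibrate through the open 2-hydroxy-1,3-diketone under the mildly acidic aqueous conditions, and the isomer with trans-fused rings B and C and an axial anomeric hydroxyl (the target) is expected to be the resting state, while C1 and C6 are untouched.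

Compound list

1 | 2,2-dimethylcyclopentane-1,3-dione | CC1(C)C(=O)CCC1=O | starting material
2 | 6,6-dimethyl-1,4-dioxaspiro[4.4]nonan-7-one | CC1(C)C(=O)CCC12OCCO2 | intermediate
3 | [(6,6-dimethyl-1,4-dioxaspiro[4.4]non-7-en-7-yl)oxy]trimethylsilane | CC1(C)C(O[Si](C)(C)C)=CCC12OCCO2 | intermediate
4 | (E)-but-2-enal (crotonaldehyde) | C/C=C/C=O | starting material
5 | (3S)-3-[(8R)-6,6-dimethyl-7-oxo-1,4-dioxaspiro[4.4]nonan-8-yl]butanal | C[C@@H](CC=O)[C@H]1CC2(OCCO2)C(C)(C)C1=O | intermediate
6 | exo-methyl diquinane ketol (1R,6S,7R); C6 methyl cis to H-7 and to the C1 oxygen | C[C@H]1CC(=O)[C@@]2(O)[C@@H]1CC3(OCCO3)C2(C)C | intermediate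
7 | bis(trimethylsilyl) derivative of 6 (C2=C5 enol ether, C1 silyl ether) | C[C@H]1C=C(O[Si](C)(C)C)[C@@]2(O[Si](C)(C)C)[C@@H]1CC3(OCCO3)C2(C)C | intermediate
8 | exo-bromoketone (bromine at C5 on the convex face, anti to the C6 hydrogen; C1 silyl ether) | C[C@H]1[C@@H](Br)C(=O)[C@@]2(O[Si](C)(C)C)[C@@H]1CC3(OCCO3)C2(C)C | intermediate (not isolated)
9 | silyl ether enone (C5=C6 double bond; C1 trimethylsilyl ether) | CC1=CC(=O)[C@@]2(O[Si](C)(C)C)[C@@H]1CC3(OCCO3)C2(C)C | intermediate (not isolated)
10 | diquinane enone ketol (1R,7R) | CC1=CC(=O)[C@@]2(O)[C@@H]1CC3(OCCO3)C2(C)C | intermediate
11 | endo-methyl diquinane ketol (1R,6R,7R); C6 methyl trans to H-7 and to the C1 oxygen | C[C@@H]1CC(=O)[C@@]2(O)[C@@H]1CC3(OCCO3)C2(C)C | intermediate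
12 | bis(trimethylsilyl) diquinane enol ether (1R,6R,7R) | C[C@@H]1C=C(O[Si](C)(C)C)[C@@]2(O[Si](C)(C)C)[C@@H]1CC3(OCCO3)C2(C)C | intermediate
13 | trichloroacetyl chloride | ClC(Cl)(Cl)C(Cl)=O | starting material
14 | dichlorocyclobutanone (C5–C4(=O)–C3Cl2–C2(OSiMe3) ring fused on the C2–C5 bond, new bonds on the convex face) | C[C@@H]1[C@H]2C(=O)C(Cl)(Cl)[C@@]2(O[Si](C)(C)C)[C@@]3(O[Si](C)(C)C)[C@@H]1CC4(OCCO4)C3(C)C | intermediate (not isolated)
15 | siloxycyclobutanone (as 14 with C3H2) | C[C@@H]1[C@H]2C(=O)C[C@@]2(O[Si](C)(C)C)[C@@]3(O[Si](C)(C)C)[C@@H]1CC4(OCCO4)C3(C)C | intermediate (not isolated)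
16 | hydroazulene 1,3-diketone ketol (1R,6R,7R) | C[C@@H]1CC(=O)CC(=O)[C@@]2(O)[C@@H]1CC3(OCCO3)C2(C)C | intermediate
17 | C5-(dimethylaminomethyl) derivative of 16 (C5 epimers) | C[C@@H]1C(CN(C)C)C(=O)CC(=O)[C@@]2(O)[C@@H]1CC3(OCCO3)C2(C)C | intermediate
18 | 4-hydroxy-5,6-dimethyl-2H-pyran-2-one | Cc1oc(=O)cc(O)c1C | starting material
19 | exo-methylene enone (C5=CH2 derivative of 16) | C[C@@H]1C(=C)C(=O)CC(=O)[C@@]2(O)[C@@H]1CC3(OCCO3)C2(C)C | intermediate (not isolated)
20 | ring-opened adduct (16 bearing the pyronylmethyl group at C5, trans to the C6 methyl) | C[C@@H]1[C@@H](Cc2c(O)c(C)c(C)oc2=O)C(=O)CC(=O)[C@@]3(O)[C@@H]1CC4(OCCO4)C3(C)C | intermediate (not isolated)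
21 | tetracyclic hemiketal (C3 methylene, C9 dioxolane) | Cc1oc(=O)c2c(c1C)O[C@]1(O)CC(=O)[C@@]3(O)[C@H](CC4(OCCO4)C3(C)C)[C@H](C)[C@H]1C2 | intermediate
22 | hemiketal triketone (as 21 with free C9 ketone) | Cc1oc(=O)c2c(c1C)O[C@]1(O)CC(=O)[C@@]3(O)[C@H](CC(=O)C3(C)C)[C@H](C)[C@H]1C2 | intermediate (not isolated)
23 | cyclic vinylogous ester (C3=C4; C2 and C9 ketones) | Cc1oc(=O)c2c(c1C)OC1=CC(=O)[C@@]3(O)[C@H](CC(=O)C3(C)C)[C@H](C)[C@H]1C2 | intermediate
24 | ring D enone (as 23 with C7=C8) | Cc1oc(=O)c2c(c1C)OC1=CC(=O)[C@@]3(O)C(=CC(=O)C3(C)C)[C@H](C)[C@H]1C2 | intermediate
25 | acetal epoxide (oxirane across C3–C4 of 24, drawn on the face that leads directly to the target) | Cc1oc(=O)c2c(c1C)O[C@]14O[C@@H]4C(=O)[C@@]3(O)C(=CC(=O)C3(C)C)[C@H](C)[C@H]1C2 | intermediate (not isolated)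
26 | CNP0525404.1, (1R,3R,4S,5R,6R) in target numbering | Cc1oc(=O)c2c(c1C)O[C@]1(O)[C@H](O)C(=O)[C@@]3(O)C(=CC(=O)C3(C)C)[C@H](C)[C@H]1C2 | target

Total step count: 14. Longest linear sequence: 14 steps (from 1; 4, 13 and 18 are bought).

Steps least certain to work

Step 9 (key step). The electrophilic zinc chloride formed with the ketene may destroy the enol ether before it reacts. Ring closure at C2 may be slow because C2 is flanked by the quaternary, silyloxy-bearing C1. The fragmentation may go through C2–C3 and merely acylate the five-membered ring. Fallback, from 12 to 15: replace the ketene by a keteniminium salt, made from N,N-dimethylacetamide with Tf2O and 2,4,6-collidine. This is a stronger, zinc-free two-carbon electrophile that adds stepwise to 12 and gives the cyclobutaniminium triflate F1. Mild aqueous bicarbonate hydrolysis of F1 gives 15 without any dechlorination, and the route is rejoined at the fluoride-triggered opening of 15.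

Step 4. The aldehyde can be lost to intermolecular aldol condensation. If C7 equilibrates more slowly than the ring closes, the minor adduct is carried through and stereochemical purity is eroded. Fallback, from 5 to 6: reductive ketyl–carbonyl coupling with SmI2 (THF, tert-butanol, −78 °C) joins C1 and C2 without base and gives the cis-diol F2. The diastereomers are separated at this stage, and Swern oxidation of the secondary alcohol then gives 6.

Step 6. The elimination may be slow because the base must reach the hydrogen on the concave face, and bromide substitution or thermal loss of the silyl ether may compete. Fallback, from 7 to 9: sulfenylation of the enol ether with PhSCl gives the C5-phenylthio ketone F3, and oxidation with m-CPBA at −78 °C gives the sulfoxide F4. F4 epimerises readily at the acidic C5, so heating in toluene (110 °C, CaCO3) lets the epimer with sulfur on the concave face undergo syn elimination to 9; the acid wash of step 6 then gives 10.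

Step 10. The third deprotonation may be incomplete, or the aggregated polyanion may react at C3 or at oxygen. Fallback, from 16 to 17: condensation with pyrrolidine (benzene, azeotropic removal of water) at the less hindered C4 carbonyl gives the enaminone F5. Its only acidic carbon is the γ-position C5, so LiN(iPr)2 (2.2 equiv) and then CH2=NMe2+ I− give the aminomethylated enaminone F6, and buffered aqueous acetic acid hydrolyses F6 to 17.

Step 13. The water formed may rehydrate the vinylogous ester, exposing C3 to oxidation; the dehydrogenation may run on to a dienone; or a hindered cyclopentanone may react too slowly. Fallback, from 23 to 24: kinetic silylation (Me3SiOTf, Et3N, −78 °C) gives the bis-silyl derivative F7 (C9=C8 enol ether, C1 silyl ether). Saegusa–Ito oxidation with Pd(OAc)2 in MeCN gives the C1 silyl ether F8 of the enone, and HF·pyridine returns 24.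

Step 14. The oxidant may attack the wrong face with slow later equilibration; the new secondary alcohol may be oxidised further; or other sites may be epoxidised. Fallback, from 24 to 26: hydrate the enol ether first (THF–H2O, PPTS) to the C3-deoxy hemiketal F9. Open F9 with Cs2CO3 at −40 °C to the C3 diketonate and hydroxylate it with 2-(phenylsulfonyl)-3-phenyloxaziridine; acidification re-closes the hemiketal to 26.

Further compounds

F1 | step 9 | cyclobutaniminium triflate (C4=N+Me2 analogue of 15) | C[C@@H]1[C@H]2C(=[N+](C)C)C[C@@]2(O[Si](C)(C)C)[C@@]3(O[Si](C)(C)C)[C@@H]1CC4(OCCO4)C3(C)C.[O-]S(=O)(=O)C(F)(F)F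
F2 | step 4 | cis-diol (C1 and C2 hydroxyls cis; exo methyl) | C[C@H]1C[C@@H](O)[C@@]2(O)[C@@H]1CC3(OCCO3)C2(C)C
F3 | step 6 | C5-phenylthio ketone (C1 trimethylsilyl ether; C5 epimers) | C[C@H]1C(Sc2ccccc2)C(=O)[C@@]3(O[Si](C)(C)C)[C@@H]1CC4(OCCO4)C3(C)C
F4 | step 6 | C5-phenylsulfinyl ketone (C1 trimethylsilyl ether; C5 epimers) | C[C@H]1C(S(=O)c2ccccc2)C(=O)[C@@]3(O[Si](C)(C)C)[C@@H]1CC4(OCCO4)C3(C)C
F5 | step 10 | enaminone (C4 pyrrolidinyl, C3=C4, C2 ketone) | C[C@@H]1CC(N2CCCC2)=CC(=O)[C@@]3(O)[C@@H]1CC4(OCCO4)C3(C)C
F6 | step 10 | C5-(dimethylaminomethyl) enaminone | C[C@@H]1C(CN(C)C)C(N2CCCC2)=CC(=O)[C@@]3(O)[C@@H]1CC4(OCCO4)C3(C)C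
F7 | step 13 | bis-silyl derivative of 23 (C9=C8 trimethylsilyl enol ether, C1 trimethylsilyl ether) | Cc1oc(=O)c2c(c1C)OC1=CC(=O)[C@@]3(O[Si](C)(C)C)[C@H](C=C(O[Si](C)(C)C)C3(C)C)[C@H](C)[C@H]1C2
F8 | step 13 | C1 trimethylsilyl ether of 24 | Cc1oc(=O)c2c(c1C)OC1=CC(=O)[C@@]3(O[Si](C)(C)C)C(=CC(=O)C3(C)C)[C@H](C)[C@H]1C2
F9 | step 14 | C3-deoxy hemiketal (target without the C3 hydroxyl) | Cc1oc(=O)c2c(c1C)O[C@]1(O)CC(=O)[C@@]3(O)C(=CC(=O)C3(C)C)[C@H](C)[C@H]1C2
A1 | alternative 1 | methyl ketal bis(triethylsilyl) ether of the target | Cc1oc(=O)c2c(c1C)O[C@]1(OC)[C@H](O[Si](CC)(CC)CC)C(=O)[C@@]3(O[Si](CC)(CC)CC)C(=CC(=O)C3(C)C)[C@H](C)[C@H]1C2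
A2 | alternative 1 | ring B/C/D dihydropyran carboxylic acid (carboxyl on C3', vinylic C4'–H, C4 methyl ketal, C1 and C3 triethylsilyl ethers) | OC(=O)C1=CO[C@]2(OC)[C@H](O[Si](CC)(CC)CC)C(=O)[C@@]3(O[Si](CC)(CC)CC)C(=CC(=O)C3(C)C)[C@H](C)[C@H]2C1
A3 | alternative 1 | but-2-yne | CC#CC
A4 | alternative 2 | hydroazulene 4-hydroxycyclopentenone (C2 dioxolane, C4 tert-butyldimethylsilyl ether) | CC1(C)C(=O)C=C2[C@]1(O)C3(OCCO3)C[C@H](O[Si](C)(C)C(C)(C)C)C[C@H]2C
A5 | alternative 2 | 2-isopropylfuran fused to ring C (furan carbons C1, C7, C8, C9) | CC(C)c1cc2c(o1)C3(OCCO3)C[C@H](O[Si](C)(C)C(C)(C)C)C[C@H]2C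
A6 | alternative 2 | Z-enedione (ring C ketone at C1, exocyclic C7=C8 bearing the isobutyryl group) | CC(C)C(=O)/C=C1\C(=O)C2(OCCO2)C[C@H](O[Si](C)(C)C(C)(C)C)C[C@H]1C
A7 | alternative 3 | hydroazulene vinylogous ester (C2 methyl enol ether, C4 ketone, C1 triethylsilyl ether) | COC1=CC(=O)C[C@@H](C)C2=CC(=O)C(C)(C)[C@@]12O[Si](CC)(CC)CC
A8 | alternative 3 | phenyl selenoester of the E-β-methoxyacrylic acid attached to C1 of the 7-isopropenyl cyclopentenone | O=C([Se]c1ccccc1)/C=C(OC)\[C@@]2(O[Si](CC)(CC)CC)C(C(C)=C)=CC(=O)C2(C)C
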